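All runs come from a simulation for substances that don't exist; the scatter is artificial.

1. A leftover opens the matter: the north-west run, which has spring's recipe, still holds 58.0% of its starting material after 40.0 h. Its pace has also fallen, with 28.3% of target in the first 15.0 h against 13 percentage points in the next 25.0 h.

common to all: free catalyst 0.39 mM

| flask | starting material | second substrate | added ligand | remark | time |
|---|---|---|---|---|---|
| north-west | 0.050 M | 0.050 M | 0.23 mM | run made earlier |  |
| north-east | 0.050 M | 0.050 M | 0.15 mM | run made earlier |  |
| east | 0.050 M | 0.050 M | 0.35 mM | run made earlier |  |
| midnight | 0.050 M | 0.0500 M (fed, over 15 h) | 0.23 mM | all else is in the flask from the start; the feed brings no volume worth counting | 40 h |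
| spring | 0.050 M | 0.0500 M | 0.23 mM | everything together at the start | 40 h |
| dusk | 0.050 M (in portions, 2, over 15 h) | 0.0500 M | 0.23 mM | first portion at the start, last at 15 h | 40 h |
| dawn | 0.050 M (fed, over 1.5 h) | 0.0500 M | 0.23 mM | all else is in the flask from the start; the feed brings no volume worth counting | 40 h |
| winter | 0.050 M (fed, over 15 h) | 0.0500 M | 0.23 mM | all else is in the flask from the start; the feed brings no volume worth counting | 40 h |

| run | time / h | target / % | starting material / % |
|---|---|---|---|
| north-west | 3.00 | 11.6 | 89.8 |
| north-west | 8.00 | 16.0 | 81.4 |
| north-west | 15.0 | 28.3 | 70.1 |
| north-west | 40.0 | 41.4 | 58.0 |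
| north-east | 2.00 | 9.0 | 90.8 |
| north-east | 4.00 | 15.8 | 84.5 |
| north-east | 10.0 | 27.1 | 72.7 |
| north-east | 25.0 | 39.6 | 60.4 |
| east | 3.00 | 6.9 | 91.7 |
| east | 8.00 | 14.7 | 84.6 |
| east | 15.0 | 22.3 | 77.3 |
| east | 25.0 | 28.8 | 71.2 |

(standard deviation of a reading: 1 percentage point)

- the flask with the highest amount of target, in percent of the starting material charged ("all alike" if they lie within 1.5 percentage points) (midnight / spring / dusk / dawn / winter / all alike)
- final target, as a percentage of the starting material charged, in midnight
- final target, as a percentage of the starting material charged, in spring
- final target, as a percentage of the starting material charged, in dusk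
- final target, as a percentage of the starting material charged, in dawn
- final target, as a percentage of the starting material charged, in winter

- the numbers in the tables scatter by 1 percentage point (one standard deviation)

2. A catalyst works in rounds and comes back after each one, so the ratio of starting material charged to catalyst charged, 128, is the number of rounds each catalyst owes for the whole charge. The north-west run has paid 53.1 by its last reading, less than it owes. The fraction of the charge turned to target, times that ratio, is the turnover number, the target made per catalyst charged.

3. A second way to the spring number comes from another flask. The readings fall together at equal values of time divided by added ligand, a ligand clock. The last reading of the north-east run comes at 0.625 of the north-west run's last time, with 0.652 of its added ligand, so the two readings stand close together on that clock. The north-east count is 50.8, and one reading's scatter is worth 1.28 rounds, so the two ways agree. My reckoning for spring is therefore 40.5%.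

4. The two ways part on the fed flasks. Read as a clock, the catalyst ages by the hour, so hours spent at low substrate are lost. Read as a count, the catalyst owes a number of rounds, whatever the hour, and midnight, spring, dusk, dawn and winter each carry 0.23 mM of added ligand to 40 h. The north-west, north-east and east runs each held 0.050 M of starting material and 0.050 M of second substrate from the start, so their readings do not separate the two. I commit to the count, which gives about 41.4% in each flask, so "all alike", though this is untested.

5. The forecast differs from that reckoning. It names spring, with 41% there, 40% in dawn, and 31%, 31% and 31% in midnight, dusk and winter, on the ground that “Slow feeds waste catalyst life at low substrate”.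

6. Highest is midnight at 67.2%, with winter at 65.2%, dusk at 50.8%, dawn at 43.6% and spring at 40.4%.

    starting material + free catalyst ⇌ catalyst intermediate A (K = 36.1 L mol⁻¹, k = 18.0 L mol⁻¹ min⁻¹)
    second substrate + free catalyst ⇌ catalyst intermediate B (K = 3350 L mol⁻¹, k = 21.2 L mol⁻¹ min⁻¹)
    catalyst intermediate A → free catalyst + target (k = 0.559 min⁻¹)
    free catalyst + added ligand ⇌ idle complex, settled at all times (K = 40000 L mol⁻¹)
    second substrate + catalyst intermediate A → spent catalyst (k = 0.272 L mol⁻¹ min⁻¹)
    catalyst intermediate B → free catalyst + second product (k = 1.01 min⁻¹)

Spent catalyst at the end is 60.2% of the catalyst charged in midnight, less than the 77.9% in spring. Midnight's count is 86.2, more than the carried 53.1. A neighbour of midnight has 9.8 × 10⁻⁵ M of free catalyst, a quarter of the charge. The carried count gives it 10.4%, and it ends at 11.6%, a count of 59.3.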